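The midnight flask is running. It holds 2.10 M of L, 1.80 M of X and 0.00120 M of J, with less X than L, so X is the limiting reagent: Q stops at 1.80 M at the latest, 85.7% of the L charged.

| flask | L | X | J | time |
|---|---|---|---|---|
| summer | 0.600 M | 1.80 M | 0.00120 M |  |
| autumn | 0.360 M | 1.56 M | 0.00120 M |  |
| spring | 1.20 M | 1.80 M | 0.00120 M |  |
| dawn | 0.600 M | 1.80 M | 0.00360 M |  |
| midnight | 2.10 M | 1.80 M | 0.00120 M | 41 min |

- summer run (time / min: [Q] / M): 1.6: 0.004; 2.8: 0.005; 4.8: 0.016; 8.2: 0.025; 14: 0.063; 24: 0.152; 41: 0.358
- autumn run (time / min: [Q] / M): 1.6: 0.004; 2.8: 0.004; 4.8: 0.008; 8.2: 0.006; 14: 0.036; 24: 0.053; 41: 0.136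
- spring run (time / min: [Q] / M): 1.6: 0; 2.8: 0.017; 4.8: 0.020; 8.2: 0.060; 14: 0.168; 24: 0.535; 41: 0.989
- dawn run (time / min: [Q] / M): 1.6: 0.035; 2.8: 0.060; 4.8: 0.104; 8.2: 0.204; 14: 0.342; 24: 0.497; 41: 0.584

(readings scatter by 0.005 M)

- Overall: L + X -> Q, with J as catalyst.
- Constant volume, constant temperature.
- The analysis sees a species whether free or bound.
- "The second partner" is X.
- An order is taken over about fifteen percent of the charge, up and down.

1. the exponent of [L] in the starting rate at the charge of the summer run (at the point where two percent of the L have become Q) (one fixed amount of Q, the same in the runs compared)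
2. the exponent of [J] in the starting rate at the charge of the summer run (at the point where two percent of the L have become Q)
3. the autumn run starts with 0.240 M less of L and of X than the summer run, and with no Q. Compared where both hold the same amount of L, once fifteen percent of what the autumn run was charged with has turned into Q, is the autumn run faster, slower or alike (within a tenth)?
4. Q in the midnight run at 41 min, as a share of the L charged
5. which of these the readings show (the loaded catalyst dies / an uncatalysed path runs beside / the product speeds the reaction / the product decays / the product reacts on with the second partner)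

The summer run speeds up while its L and X fall, so we divide each rate by [L][X] at the middle of a window.

| Summer window | Mean [Q] | Rate | Rate/([L][X]) |
|---|---|---|---|
| 14 min to 24 min | 0.107 M | 0.00890 M/min | 0.0107 /M/min |
| 24 min to 41 min | 0.255 M | 0.0121 M/min | 0.0227 /M/min |

A straight line through these two rows has slope 0.0817 /M²/min, the path through Q, and intercept 0.00189 /M/min, the starting path. Intercept over slope gives 0.0231 M, the handover concentration: the [Q] at which the two paths carry equal rates. It is a reading, and with a scatter of 0.005 M on each point it is rough.

At 0.0120 M of Q, the point asked about in the summer run, the starting path carries 65.8% of the rate. In the dawn run, with 3.00 times the J, the early ratio is 0.0198 /M/min, about 10.5 times the intercept, near the 9.00 of a squared dependence. We take the path through Q as independent of J, which makes our [J] exponent 2 times that share, 1.32.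

The forecast differs, with 1.7 for J and 1 for L. It expects slower for the autumn run and the product speeds the reaction, from “Every run speeds up beyond what its depleting charge allows”. For midnight it expects 77%, which would leave 0.183 M of X when you come, with [Q] at 70.0 times the handover concentration.

The midnight flask gives 78.6% at 41 min. The exponents are 0.75 for L and 1.4 for J, the autumn run is slower, and the finding is the product speeds the reaction.

    J + L ⇌ JL, settled at all times (0.7040 /M)
    J + X ⇌ JX, settled at all times (0.4070 /M)
    JL + JX → Q + 2 J (23880 /M/min)
    L + X + Q → 2 Q (0.08280 /M²/min)

The [J] exponent lies below the forecast's and above ours. In the dawn run the handover concentration becomes 0.208 M, so at 0.0120 M of Q we reckon 0.0189 M/min, and the dawn rate there is 0.021 M/min.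

The readings were computed from invented constants; the scatter is artificial.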